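**Retrosynthetic overview**
1. The plan rests on one feature of the coumarin: the C8 acyl carbon lies between two ring-bound oxygens, O1 on C8a and the methoxy oxygen on C7. Removing C2–C3–C4 of the pyranone (ring B) and the O-methyl group leaves a 2-acylresorcinol with two equivalent hydroxyls and two equivalent ortho CH positions, already holding the C2' stereocentre.
2. Disconnections, last to first: the C7 O–CH3 bond; ring B through C4–C4a and O1–C2 from the 2-acylresorcinol 12 and ethyl propiolate 13; the C2' O–acyl (senecioate) bond; the aryl–C1' bond from C2-lithiated resorcinol bis(methoxymethyl) ether and a Weinreb amide of the O-silylated (R)-hydroxy acid.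
3. Ring order: ring A (benzene) is bought as resorcinol and ring B is the only ring made (step 8). The single stereocentre is bought with acid 3 and carried through without breaking a bond to it.

Key step: step 8

Assumption: coumarin numbering is used (O1, C2–C8a; C1' is the ketone carbon, C2' the stereocentre). The target is (R) at C2', the same spatial arrangement as C2 of (R)-2-hydroxy-3-methylbutanoic acid, and the two ortho CH positions of the 2,6-dihydroxyaryl ketone count as equivalent because rotation about the aryl–C1' bond interchanges them.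

**Route**

Step 1
Reactants: 1 resorcinol
Product: 2 1,3-bis(methoxymethoxy)benzene
Conditions: NaH (2.4 equiv), MOMCl (2.4 equiv), DMF, 0 °C → rt
Reagents that add atoms: chloromethyl methyl ether, COCCl
Why: Double Williamson-type O-alkylation of the bis-phenoxide by the reactive α-chloro ether should install two acetal groups that tolerate organolithium reagents and later direct lithiation to C2.

Step 2
Reactants: 3 (R)-2-hydroxy-3-methylbutanoic acid
Product: 4 (2R)-2-hydroxy-N-methoxy-N,3-dimethylbutanamide
Conditions: MeNH(OMe)·HCl, EDC·HCl, HOBt, N-methylmorpholine, CH2Cl2, 0 °C → rt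
Reagents that add atoms: N,O-dimethylhydroxylamine hydrochloride, CNOC.Cl
Why: Carbodiimide/HOBt amide coupling, in which the active ester is taken by the far more nucleophilic amine nitrogen than by the free secondary hydroxyl, and an α-hydroxy acid has no oxazolone pathway, so the configuration of 3 should be kept.

Step 3
Reactants: 4 (2R)-2-hydroxy-N-methoxy-N,3-dimethylbutanamide
Product: 5 (2R)-2-[(tert-butyldimethylsilyl)oxy]-N-methoxy-N,3-dimethylbutanamide
Conditions: TBSOTf, 2,6-lutidine, CH2Cl2, 0 °C
Reagents that add atoms: tert-butyldimethylsilyl trifluoromethanesulfonate, CC(C)(C)[Si](C)(C)OS(=O)(=O)C(F)(F)F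
Why: O-Silylation of the hindered secondary alcohol with a silyl triflate and a hindered pyridine base masks the hydroxyl against the aryllithium of step 4 without touching a bond to the stereocentre.

Step 4
Reactants: 2 1,3-bis(methoxymethoxy)benzene; 5 (2R)-2-[(tert-butyldimethylsilyl)oxy]-N-methoxy-N,3-dimethylbutanamide
Product: 8 (2R)-1-[2,6-bis(methoxymethoxy)phenyl]-2-[(tert-butyldimethylsilyl)oxy]-3-methylbutan-1-one, via aryllithium 6 (not isolated), via lithium hemiaminal alkoxide 7 (not isolated)
Conditions: 2 (1.4 equiv), n-BuLi (1.3 equiv), THF, 0 °C, 1 h; then 5 (1.0 equiv), −78 → 0 °C; sat. aq NH4Cl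
Reagents that add atoms: none
Why: Directed ortho-metalation removes the C2 proton between the two lithium-coordinating acetal oxygens, and the aryllithium adds once to the amide (Weinreb ketone synthesis) because the chelated adduct 7 persists until the quench, so no enolisable ketone meets the base and the α-centre should stay intact.

Step 5
Reactants: 8 (2R)-1-[2,6-bis(methoxymethoxy)phenyl]-2-[(tert-butyldimethylsilyl)oxy]-3-methylbutan-1-one
Product: 9 (2R)-1-[2,6-bis(methoxymethoxy)phenyl]-2-hydroxy-3-methylbutan-1-one
Conditions: HF·pyridine, pyridine, THF, 0 °C → rt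
Reagents that add atoms: none
Why: Fluoride-driven Si–O cleavage under buffered, weakly acidic conditions should free the alcohol while the aryl acetals survive and the ketol is neither enolised nor isomerised.

Step 6
Reactants: 9 (2R)-1-[2,6-bis(methoxymethoxy)phenyl]-2-hydroxy-3-methylbutan-1-one; 10 3-methylbut-2-enoyl chloride
Product: 11 (2R)-1-[2,6-bis(methoxymethoxy)phenyl]-3-methyl-1-oxobutan-2-yl 3-methylbut-2-enoate
Conditions: 10 (1.5 equiv), pyridine, DMAP (cat.), CH2Cl2, 0 °C → rt
Reagents that add atoms: none
Why: O-Acylation through the acylpyridinium ion (nucleophilic catalysis), in which pyridine in place of a trialkylamine should suppress dehydrochlorination of 10 to the vinylketene that would give the deconjugated ester, and the C–O bond at the stereocentre is not broken.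

Step 7
Reactants: 11 (2R)-1-[2,6-bis(methoxymethoxy)phenyl]-3-methyl-1-oxobutan-2-yl 3-methylbut-2-enoate
Product: 12 (2R)-1-(2,6-dihydroxyphenyl)-3-methyl-1-oxobutan-2-yl 3-methylbut-2-enoate
Conditions: HCl (1.25 M in MeOH), CH2Cl2, 0 °C → rt
Reagents that add atoms: none
Why: Acid-catalysed acetal exchange to methanol cleaves both aryl methoxymethyl ethers, which are especially labile ortho to a carbonyl group, while the hindered conjugated ester should resist methanolysis at room temperature and no base is present to enolise the ketone.

Step 8
Reactants: 12 (2R)-1-(2,6-dihydroxyphenyl)-3-methyl-1-oxobutan-2-yl 3-methylbut-2-enoate; 13 ethyl propiolate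
Product: 15 (2R)-1-(7-hydroxy-2-oxo-2H-chromen-8-yl)-3-methyl-1-oxobutan-2-yl 3-methylbut-2-enoate, via Z-cinnamate 14 (not isolated)
Conditions: 13 (1.3 equiv), Pd(OAc)2 (5 mol %), CF3CO2H/CH2Cl2 (4:1), rt
Reagents that add atoms: none
Why: Pd(OAc)2 in CF3CO2H gives a cationic divalent palladium species that binds the triple bond of 13, and the arene attacks the alkyne terminus in a Friedel–Crafts sense through the ring carbon ortho to one hydroxyl and para to the other; protonolysis of the vinyl–palladium bond completes a trans hydroarylation and gives the Z-cinnamate 14. The closest known reaction type is the palladium-catalysed hydroarylation–lactonisation of phenols with propiolates, a mild Pechmann-type coumarin synthesis. Ring B closes by 6-exo-trig attack of the adjacent phenol oxygen on the ester carbonyl (O1–C2) with loss of ethanol, which the Z geometry of 14 permits, after the C4–C4a bond has been made intermolecularly. No stereocentre is formed, and the C2' centre sits in a non-basic medium in which the hindered aryl ketone is not expected to enolise at room temperature. The step needs site selectivity and a single annulation: the two activated CH positions of 12 are interchanged by rotation about the aryl–C1' bond, the third CH is meta to both hydroxyls, and the new lactone withdraws electron density so that a small excess of 13 should not react twice. The two hydroxyl donors are expected to outweigh the chelated acyl group, and the electron-poor double bond of the senecioate is no partner for this electrophilic catalyst.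

Step 9
Reactants: 15 (2R)-1-(7-hydroxy-2-oxo-2H-chromen-8-yl)-3-methyl-1-oxobutan-2-yl 3-methylbut-2-enoate
Product: 16 (2R)-1-(7-methoxy-2-oxo-2H-chromen-8-yl)-3-methyl-1-oxobutan-2-yl 3-methylbut-2-enoate
Conditions: MeI (excess), Ag2O, CH2Cl2, rt, dark
Reagents that add atoms: iodomethane, CI
Why: Purdie-type O-methylation, in which Ag2O takes the acidic C7 phenol proton and assists departure of iodide, so no soluble strong base is present that could enolise the α-acyloxy ketone or cleave the ester.

**Compound list**
1 | resorcinol (benzene-1,3-diol) | Oc1cccc(O)c1 | starting material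
2 | 1,3-bis(methoxymethoxy)benzene | COCOc1cccc(OCOC)c1 | intermediate
3 | (R)-2-hydroxy-3-methylbutanoic acid | OC(=O)[C@H](O)C(C)C | starting material
4 | (2R)-2-hydroxy-N-methoxy-N,3-dimethylbutanamide | CON(C)C(=O)[C@H](O)C(C)C | intermediate
5 | (2R)-2-[(tert-butyldimethylsilyl)oxy]-N-methoxy-N,3-dimethylbutanamide | CON(C)C(=O)[C@H](O[Si](C)(C)C(C)(C)C)C(C)C | intermediate
6 | [2,6-bis(methoxymethoxy)phenyl]lithium (formed in the flask) | [Li]c1c(OCOC)cccc1OCOC | intermediate
7 | lithium (2R)-1-[2,6-bis(methoxymethoxy)phenyl]-2-[(tert-butyldimethylsilyl)oxy]-1-[methoxy(methyl)amino]-3-methylbutan-1-olate (formed in the flask, C1 not defined) | CON(C)C(O[Li])(c1c(OCOC)cccc1OCOC)[C@H](O[Si](C)(C)C(C)(C)C)C(C)C | intermediate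
8 | (2R)-1-[2,6-bis(methoxymethoxy)phenyl]-2-[(tert-butyldimethylsilyl)oxy]-3-methylbutan-1-one | COCOc1cccc(OCOC)c1C(=O)[C@H](O[Si](C)(C)C(C)(C)C)C(C)C | intermediate
9 | (2R)-1-[2,6-bis(methoxymethoxy)phenyl]-2-hydroxy-3-methylbutan-1-one | COCOc1cccc(OCOC)c1C(=O)[C@H](O)C(C)C | intermediate
10 | 3-methylbut-2-enoyl chloride | CC(C)=CC(Cl)=O | starting material
11 | (2R)-1-[2,6-bis(methoxymethoxy)phenyl]-3-methyl-1-oxobutan-2-yl 3-methylbut-2-enoate | COCOc1cccc(OCOC)c1C(=O)[C@H](OC(=O)C=C(C)C)C(C)C | intermediate
12 | (2R)-1-(2,6-dihydroxyphenyl)-3-methyl-1-oxobutan-2-yl 3-methylbut-2-enoate | Oc1cccc(O)c1C(=O)[C@H](OC(=O)C=C(C)C)C(C)C | intermediate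
13 | ethyl propiolate | CCOC(=O)C#C | starting material
14 | ethyl (2Z)-3-[2,4-dihydroxy-3-[(2R)-3-methyl-2-[(3-methylbut-2-enoyl)oxy]butanoyl]phenyl]prop-2-enoate (formed in the flask) | CCOC(=O)/C=C\c1ccc(O)c(C(=O)[C@H](OC(=O)C=C(C)C)C(C)C)c1O | intermediate
15 | (2R)-1-(7-hydroxy-2-oxo-2H-chromen-8-yl)-3-methyl-1-oxobutan-2-yl 3-methylbut-2-enoate | Oc1ccc2ccc(=O)oc2c1C(=O)[C@H](OC(=O)C=C(C)C)C(C)C | intermediate
16 | (2R)-1-(7-methoxy-2-oxo-2H-chromen-8-yl)-3-methyl-1-oxobutan-2-yl 3-methylbut-2-enoate | COc1ccc2ccc(=O)oc2c1C(=O)[C@H](OC(=O)C=C(C)C)C(C)C | target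

**Step count**
Total steps: 9. Longest linear sequence: 8 steps (3 → 16 through steps 2–9); the resorcinol branch joins in step 4.

**Steps most likely to fail**

Step 8. The acyl group lowers the nucleophilicity of the arene, so attack on the palladium-bound alkyne may be slower than oligomerisation of the propiolate. Forcing the reaction with heat or more alkyne invites a second annulation at the remaining hydroxyl or slow acid-mediated enolisation at C2'. The fallback makes the C4–C4a bond by cross-coupling instead of electrophilic substitution. Starting from 12, mono-iodination with N-iodosuccinimide (1.0 equiv, cat. CF3CO2H, MeCN, 0 °C) should give (2R)-1-(2,6-dihydroxy-3-iodophenyl)-3-methyl-1-oxobutan-2-yl 3-methylbut-2-enoate F1. The iodinating agent is a much stronger electrophile than the activated alkyne, and the equivalence of the two ortho positions again settles the site. Stille coupling of F1 with the known reagent ethyl (Z)-3-(tributylstannyl)prop-2-enoate (SMILES CCCC[Sn](CCCC)(CCCC)/C=C\C(=O)OCC; Pd(PPh3)4, zerovalent palladium, CuI, DMF, 50 °C) should give the Z-cinnamate 14 with retention of alkene geometry. Compound 14 lactonises as in step 8, and the route is rejoined at 15.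

Step 4. Addition of the doubly ortho-substituted aryllithium to the α-branched, silyloxy-bearing amide may be slow for steric reasons. The aryllithium may then act as a base, causing α-deprotonation with loss of configuration or elimination across the N–OMe group. The fallback uses a smaller, more electrophilic carbonyl partner. Starting from 5, reduction with i-Bu2AlH (THF, −78 °C) should stop at (2R)-2-[(tert-butyldimethylsilyl)oxy]-3-methylbutanal F2, which is used at once. Addition of aryllithium 6 (generated from 2 as in step 4) at −78 °C should give (2R)-1-[2,6-bis(methoxymethoxy)phenyl]-2-[(tert-butyldimethylsilyl)oxy]-3-methylbutan-1-ol F3 as a mixture of C1 epimers. Oxidation with Dess–Martin periodinane (CH2Cl2, rt) removes that centre and rejoins the route at 8.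

Step 9. O-Alkylation may lag because the C7 hydroxyl is held in a hydrogen bond to the C1' carbonyl and shielded by the branched side chain. Long exposure to Ag2O then risks enolisation at C2' or cleavage or migration of the senecioyl group. The fallback reverses the order of methylation and esterification, so the methylation meets no α-acyloxy ketone. Starting from 9, methanolic HCl as in step 7 should give the triol (2R)-1-(2,6-dihydroxyphenyl)-2-hydroxy-3-methylbutan-1-one F4. Annulation of F4 with 13 under the conditions of step 8 should pass through ethyl (2Z)-3-{2,4-dihydroxy-3-[(2R)-2-hydroxy-3-methylbutanoyl]phenyl}prop-2-enoate F5 (not isolated) to 7-hydroxy-8-[(2R)-2-hydroxy-3-methylbutanoyl]-2H-chromen-2-one F6. MeI and K2CO3 in acetone at rt should alkylate only the acidic coumarin phenol and give 8-[(2R)-2-hydroxy-3-methylbutanoyl]-7-methoxy-2H-chromen-2-one F7. Esterification of F7 with 10 under the conditions of step 6 comes back to the route at the target 16.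

**Further compounds**
F1 | step 8 | (2R)-1-(2,6-dihydroxy-3-iodophenyl)-3-methyl-1-oxobutan-2-yl 3-methylbut-2-enoate | Oc1ccc(I)c(O)c1C(=O)[C@H](OC(=O)C=C(C)C)C(C)C
F2 | step 4 | (2R)-2-[(tert-butyldimethylsilyl)oxy]-3-methylbutanal | O=C[C@H](O[Si](C)(C)C(C)(C)C)C(C)C
F3 | step 4 | (2R)-1-[2,6-bis(methoxymethoxy)phenyl]-2-[(tert-butyldimethylsilyl)oxy]-3-methylbutan-1-ol (both C1 epimers) | COCOc1cccc(OCOC)c1C(O)[C@H](O[Si](C)(C)C(C)(C)C)C(C)C
F4 | step 9 | (2R)-1-(2,6-dihydroxyphenyl)-2-hydroxy-3-methylbutan-1-one | Oc1cccc(O)c1C(=O)[C@H](O)C(C)C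
F5 | step 9 | ethyl (2Z)-3-{2,4-dihydroxy-3-[(2R)-2-hydroxy-3-methylbutanoyl]phenyl}prop-2-enoate | CCOC(=O)/C=C\c1ccc(O)c(C(=O)[C@H](O)C(C)C)c1O
F6 | step 9 | 7-hydroxy-8-[(2R)-2-hydroxy-3-methylbutanoyl]-2H-chromen-2-one | Oc1ccc2ccc(=O)oc2c1C(=O)[C@H](O)C(C)C
F7 | step 9 | 8-[(2R)-2-hydroxy-3-methylbutanoyl]-7-methoxy-2H-chromen-2-one | COc1ccc2ccc(=O)oc2c1C(=O)[C@H](O)C(C)C
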